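The synthesis rests on cutting the C7a–CH3 bond and the O1–C2 lactone bond of the bicycle. C7a carries only CH3, O1, C7 and C3a. It is therefore the carbonyl carbon of a (Z)-2-(2-oxocyclohexylidene)acetic acid, stored as its ring tautomer, a 7a-hydroxybutenolide. Singlet oxygen delivers that butenolide from a 4,5,6,7-tetrahydrobenzofuran. In one operation a methylcerium reagent opens this pseudoacid and adds to the C7a ketone from the equatorial side, because an axial C4 methyl guards the other side. Acid then recloses the five-membered ring, so the 6S silyl ether fixes 7aR. The precursor is the (6S)-6-silyloxy-7a-hydroxy-4,4-dimethyl butenolide, and C6 comes from epichlorohydrin.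

Key step: step 6

Remarks on the chemistry

* **Numbering.** Benzofuranone numbering is used throughout (O1, C2 carbonyl, C3, C3a, C4 gem-dimethyl, C5, C6 oxygenated, C7, C7a). The "3-O" of the trivial name is the C6 oxygen.
* **Configuration.** The target SMILES reads 6S,7aR. C6–O and C7a–CH3 lie on one face and O1 on the other, and both substituents are axial in the lactone.
* **Choice of epichlorohydrin enantiomer.** The C–O bond of the epichlorohydrin stereocentre is never broken. The isopropenyl group is attached first, so the epoxide CH2 of epichlorohydrin becomes C5 and the CH2Cl carbon becomes C7. This order requires the (S)-enantiomer; attaching the furan first would require the (R)-enantiomer.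
* **Ring closure.** The C3a–C4 bond is closed from a 3-bromofuran by palladium and not by protonating the alkene of a C3–H furan. In a 2-alkylfuran the free α-position is the more nucleophilic site, and both the furan and the silyl ether suffer in strong acid. The bromine fixes the site of ring closure and lets the TBS group be kept.
* **Assumption.** Compound 13 is drawn as its bromomagnesium salt, although the counter-ion in the flask is a Mg/Ce mixture.

Step 1
Reactants: 1 (S)-epichlorohydrin; 2 isopropenylmagnesium bromide
Product: 4 (2S)-2-(2-methylprop-2-en-1-yl)oxirane, via chlorohydrin 3 (not isolated)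
Conditions: CuI (10 mol %), THF, −40 °C; sat. aq NH4Cl; crude 3, powdered NaOH, Et2O, rt; distil
Reagents that add atoms: isopropenylmagnesium bromide (2), CC(=C)[Mg]Br
Why: Copper-catalysed Grignard opening of a terminal epoxide occurs at the unhindered CH2, and the chlorohydrin then closes by intramolecular Williamson displacement of the primary chloride, so the C–O bond of the stereocentre is untouched and its configuration is carried over (descriptor stays S).

Step 2
Reactants: 4 (2S)-2-(2-methylprop-2-en-1-yl)oxirane; 5 3-bromofuran
Product: 7 (2S)-1-(3-bromofuran-2-yl)-4-methylpent-4-en-2-ol, via 3-bromo-2-furyllithium 6 (not isolated)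
Conditions: 5 (slight excess over base), LDA (commercial), THF, −78 °C; then 4, −78 °C → rt; H2O
Reagents that add atoms: none
Why: Directed deprotonation removes the most acidic proton of 5 (C2–H, flanked by O and Br), and the furyllithium opens the monosubstituted epoxide by SN2 attack at its CH2 terminus, which again leaves the carbinol stereocentre untouched.

Step 3
Reactants: 7 (2S)-1-(3-bromofuran-2-yl)-4-methylpent-4-en-2-ol
Product: 8 (2S)-1-(3-bromofuran-2-yl)-2-(tert-butyldimethylsilyloxy)-4-methylpent-4-ene
Conditions: TBSCl, imidazole, DMF, rt
Reagents that add atoms: tert-butyldimethylsilyl chloride, CC(C)(C)[Si](C)(C)Cl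
Why: Imidazole-promoted silylation of a secondary alcohol gives an ether that tolerates palladium, singlet oxygen and organocerium reagents and later anchors the ring conformation.

Step 4
Reactants: 8 (2S)-1-(3-bromofuran-2-yl)-2-(tert-butyldimethylsilyloxy)-4-methylpent-4-ene
Product: 9 (6S)-6-(tert-butyldimethylsilyloxy)-4,4-dimethyl-4,5,6,7-tetrahydro-1-benzofuran
Conditions: Pd(PPh3)4 (5 mol %), HCO2Na, DMF, 85 °C
Reagents that add atoms: none
Why: In this intramolecular reductive Heck reaction, oxidative addition at C3–Br and 6-exo-trig carbopalladation of the 1,1-disubstituted alkene form C3a–C4, and the neopentyl alkylpalladium, which has no β-hydrogen, is reduced by formate to the second methyl, so the site of closure is fixed and no new stereocentre arises.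

Step 5
Reactants: 9 (6S)-6-(tert-butyldimethylsilyloxy)-4,4-dimethyl-4,5,6,7-tetrahydro-1-benzofuran
Product: 11 (6S)-6-(tert-butyldimethylsilyloxy)-7a-hydroxy-4,4-dimethyl-5,6,7,7a-tetrahydro-1-benzofuran-2(4H)-one (both C7a anomers), via endoperoxide 10 (not isolated)
Conditions: O2, tetraphenylporphyrin (cat.), visible light, i-Pr2NEt, CH2Cl2, −78 °C → rt
Reagents that add atoms: dioxygen (as singlet oxygen), O=O
Why: [4+2] cycloaddition of singlet oxygen across the furan α-carbons C2 and C7a gives 10, whose only α-hydrogen (C2–H) is removed by the amine in a Kornblum–DeLaMare fragmentation, so C2 must become the lactone carbonyl and C7a the hemiketal carbon, whose configuration is erased in step 6.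

Step 6
Reactants: 11 (6S)-6-(tert-butyldimethylsilyloxy)-7a-hydroxy-4,4-dimethyl-5,6,7,7a-tetrahydro-1-benzofuran-2(4H)-one; 12 methylmagnesium bromide
Product: 15 (6S,7aR)-6-(tert-butyldimethylsilyloxy)-4,4,7a-trimethyl-5,6,7,7a-tetrahydro-1-benzofuran-2(4H)-one (O-TBS-loliolide), via Z-keto carboxylate 13 (not isolated), via hydroxy acid 14 (not isolated)
Conditions: anhydrous CeCl3 and 12 (ca. 4 equiv each), THF, −78 °C; add 11, −78 → −20 °C; 1 M HCl, 0 °C → rt
Reagents that add atoms: methylmagnesium bromide (12), C[Mg]Br
Why: The first equivalent of the methylcerium reagent removes the hemiketal proton of 11, the 7a-alkoxide collapses by ring–chain tautomerism to Z-keto carboxylate 13, a further equivalent adds 1,2 to the freed C7a ketone (new C7a–CH3 bond), and acidification gives hydroxy acid 14, which lactonises at once because the Z alkene holds the tertiary OH next to the carboxyl. The closest known reaction type is the addition of Grignard and organocerium reagents to γ-hydroxybutenolide pseudoacids and 2-acylbenzoic acids, which gives γ,γ-disubstituted butenolides and phthalides after acid work-up. The butenolide ring (O1, C2, C3, C3a, C7a) recloses by 5-exo-trig addition–elimination of the C7a oxygen at the C2 carboxyl, forming O1–C2 with loss of water and leaving the C7a–O bond intact, so the configuration set in the addition is kept. C7a is controlled by C6 through the chair of 13: the silyl ether sits equatorial (the flipped chair would place it syn-axial to a C4 methyl), one C4 methyl is then axial and 1,3 to C7a and closes the axial trajectory as in 3,3,5-trimethylcyclohexanone, so the methyl arrives equatorially on the face of the C6 oxygen, which is 7aR. After closure the six-membered ring flips, because O1 must lie in the butenolide plane, and CH3 and OTBS end up axial as in loliolide. The step needs 1,2- over 1,4-addition (C3 is β to the ketone) and addition over C7 enolisation with E1cB loss of silanolate, and both should be secured by the oxophilic, weakly basic cerium reagent at low temperature and by the carboxylate charge, which shields C2 and lowers the acceptor character of C3.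

Step 7
Reactants: 15 O-TBS-loliolide
Product: 16 (−)-loliolide, (6S,7aR)-6-hydroxy-4,4,7a-trimethyl-5,6,7,7a-tetrahydro-1-benzofuran-2(4H)-one
Conditions: 48 % aq HF, MeCN, 0 °C → rt
Reagents that add atoms: none
Why: Fluoride-driven Si–O cleavage by the small HF molecule reaches the hindered axial ether under mildly acidic conditions that leave the lactone closed and both stereocentres untouched.

Step 8
Reactants: 16 (−)-loliolide; 17 palmitoyl chloride
Product: 18 (−)-3-O-palmitoylloliolide, (6S,7aR)-4,4,7a-trimethyl-2-oxo-2,4,5,6,7,7a-hexahydro-1-benzofuran-6-yl hexadecanoate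
Conditions: Et3N, DMAP (cat.), CH2Cl2, 0 °C → rt
Reagents that add atoms: palmitoyl chloride (17), CCCCCCCCCCCCCCCC(=O)Cl
Why: DMAP-catalysed O-acylation takes place at oxygen with retention at C6, and although the axial alcohol is flanked by two syn-axial methyls it is the only nucleophile in the molecule.

Compound list

1 | (S)-epichlorohydrin, (2S)-2-(chloromethyl)oxirane | ClC[C@@H]1CO1 | starting material
2 | isopropenylmagnesium bromide | CC(=C)[Mg]Br | starting material
3 | (2S)-1-chloro-4-methylpent-4-en-2-ol | CC(=C)C[C@H](O)CCl | intermediate
4 | (2S)-2-(2-methylprop-2-en-1-yl)oxirane | CC(=C)C[C@H]1CO1 | intermediate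
5 | 3-bromofuran | Brc1ccoc1 | starting material
6 | (3-bromofuran-2-yl)lithium | [Li]c1occc1Br | intermediate
7 | (2S)-1-(3-bromofuran-2-yl)-4-methylpent-4-en-2-ol | CC(=C)C[C@H](O)Cc1occc1Br | intermediate
8 | (2S)-1-(3-bromofuran-2-yl)-2-(tert-butyldimethylsilyloxy)-4-methylpent-4-ene | CC(=C)C[C@H](O[Si](C)(C)C(C)(C)C)Cc1occc1Br | intermediate
9 | (6S)-6-(tert-butyldimethylsilyloxy)-4,4-dimethyl-4,5,6,7-tetrahydro-1-benzofuran | CC1(C)C[C@H](O[Si](C)(C)C(C)(C)C)Cc2occc12 | intermediate
10 | (6S)-6-(tert-butyldimethylsilyloxy)-4,4-dimethyl-2,7a-epidioxy-2,4,5,6,7,7a-hexahydro-1-benzofuran (furan endoperoxide, both faces) | CC1(C)C[C@H](O[Si](C)(C)C(C)(C)C)CC23OOC(O2)C=C13 | intermediate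
11 | (6S)-6-(tert-butyldimethylsilyloxy)-7a-hydroxy-4,4-dimethyl-5,6,7,7a-tetrahydro-1-benzofuran-2(4H)-one (anomer mixture) | CC1(C)C[C@H](O[Si](C)(C)C(C)(C)C)CC2(O)OC(=O)C=C12 | intermediate
12 | methylmagnesium bromide | C[Mg]Br | starting material
13 | bromomagnesium (2Z)-2-[(4S)-4-(tert-butyldimethylsilyloxy)-2,2-dimethyl-6-oxocyclohexylidene]acetate | CC1(C)C[C@H](O[Si](C)(C)C(C)(C)C)CC(=O)/C1=C\C(=O)[O-].[Mg+2].[Br-] | intermediate
14 | (2Z)-2-[(4S,6R)-4-(tert-butyldimethylsilyloxy)-6-hydroxy-2,2,6-trimethylcyclohexylidene]acetic acid | CC1(C)C[C@H](O[Si](C)(C)C(C)(C)C)C[C@@](C)(O)/C1=C\C(O)=O | intermediate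
15 | (6S,7aR)-6-(tert-butyldimethylsilyloxy)-4,4,7a-trimethyl-5,6,7,7a-tetrahydro-1-benzofuran-2(4H)-one | CC1(C)C[C@H](O[Si](C)(C)C(C)(C)C)C[C@@]2(C)OC(=O)C=C12 | intermediate
16 | (−)-loliolide, (6S,7aR)-6-hydroxy-4,4,7a-trimethyl-5,6,7,7a-tetrahydro-1-benzofuran-2(4H)-one | CC1(C)C[C@H](O)C[C@@]2(C)OC(=O)C=C12 | intermediate
17 | palmitoyl chloride | CCCCCCCCCCCCCCCC(=O)Cl | starting material
18 | (−)-3-O-palmitoylloliolide | CCCCCCCCCCCCCCCC(=O)O[C@H]1CC(C)(C)C2=CC(=O)O[C@]2(C)C1 | target

Total step count: 8. Longest linear sequence: 8 steps (1 → 18).

Steps most likely to fail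

**Step 6.**
* Risk: enolisation toward C7 could expel the silyloxy group, methyl could be delivered in conjugate fashion to C3, or facial selectivity could erode if the keto carboxylate reacts through a metal-bridged non-chair conformer.
* Fallback, from 11 back to 15: the acidic proton and the charge are removed before the methyl is introduced.
* Alkylation of the carboxylate tautomer of 11 (MeI, KHCO3, DMF, rt) should give the open-chain methyl (2Z)-2-[(4S)-4-(tert-butyldimethylsilyloxy)-2,2-dimethyl-6-oxocyclohexylidene]acetate F1.
* Methyltriisopropoxytitanium (from MeLi and ClTi(Oi-Pr)3, Et2O/CH2Cl2, −40 °C → rt) is non-basic, adds to ketones but not to esters, and strongly prefers equatorial attack on cyclohexanones.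
* It should give the tertiary methyl (2Z)-2-[(4S,6R)-4-(tert-butyldimethylsilyloxy)-6-hydroxy-2,2,6-trimethylcyclohexylidene]acetate F2.
* F2 lactonises by transesterification on mild acid treatment (PPTS, CH2Cl2) and rejoins the route at 15.

**Step 4.**
* Risk: the furylpalladium species could capture hydride before the 6-exo insertion, giving plain hydrodebromination, or oxidative addition to the electron-rich bromofuran could be slow.
* Fallback, from 8 back to 9: the same C3a–C4 bond is closed by cation chemistry instead of palladium.
* Bromine–lithium exchange (n-BuLi, THF, −78 °C) gives the 3-lithiofuran silyl ether F3.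
* Quenching with water gives (2S)-2-(tert-butyldimethylsilyloxy)-1-(furan-2-yl)-4-methylpent-4-ene F4. This is also what the failure mode itself would deliver, so that material is not lost.
* Catalytic TfOH in dilute CH2Cl2 at low temperature protonates the 1,1-disubstituted alkene to the tertiary cation, which furan C3 captures in a six-ring intramolecular Friedel–Crafts alkylation to give 9.
* High dilution is needed because the free α-position competes intermolecularly, which is why this closure is only the reserve.

**Step 2.**
* Risk: the inductively stabilised bromofuryllithium could open the epoxide sluggishly, with base-induced isomerisation of the epoxide or bromine scrambling on warming, and the volatile epoxide 4 could be lost.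
* Fallback, from 5 back to 7: the order of the two C–C bond formations is inverted, so the weaker nucleophile meets the more electrophilic epoxide and the reliable cuprate opening comes second.
* Compound 5 is lithiated as before to 6 and treated at −78 → −30 °C with purchased (R)-epichlorohydrin (ClC[C@H]1CO1). A cold aqueous quench gives (2R)-1-(3-bromofuran-2-yl)-3-chloropropan-2-ol F5.
* NaOH in Et2O closes F5 to the non-volatile (2R)-2-[(3-bromofuran-2-yl)methyl]oxirane F6.
* Reagent 2 with catalytic CuI (THF, −40 °C) opens F6 at its CH2 terminus to give 7 with the same S configuration.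

Further compounds

F1 | step 6 | methyl (2Z)-2-[(4S)-4-(tert-butyldimethylsilyloxy)-2,2-dimethyl-6-oxocyclohexylidene]acetate | CC1(C)C[C@H](O[Si](C)(C)C(C)(C)C)CC(=O)/C1=C\C(=O)OC
F2 | step 6 | methyl (2Z)-2-[(4S,6R)-4-(tert-butyldimethylsilyloxy)-6-hydroxy-2,2,6-trimethylcyclohexylidene]acetate | CC1(C)C[C@H](O[Si](C)(C)C(C)(C)C)C[C@@](C)(O)/C1=C\C(=O)OC
F3 | step 4 | {2-[(2S)-2-(tert-butyldimethylsilyloxy)-4-methylpent-4-en-1-yl]furan-3-yl}lithium | CC(=C)C[C@H](O[Si](C)(C)C(C)(C)C)Cc1occc1[Li]
F4 | step 4 | (2S)-2-(tert-butyldimethylsilyloxy)-1-(furan-2-yl)-4-methylpent-4-ene | CC(=C)C[C@H](O[Si](C)(C)C(C)(C)C)Cc1ccco1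
F5 | step 2 | (2R)-1-(3-bromofuran-2-yl)-3-chloropropan-2-ol | ClC[C@H](O)Cc1occc1Br
F6 | step 2 | (2R)-2-[(3-bromofuran-2-yl)methyl]oxirane | Brc1ccoc1C[C@@H]1CO1
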